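## Retrosynthetic overview

1. Ring D is closed last by a ketyl–alkyne 5-exo-dig cyclisation (C13–C16) of an 8β-propargyl 13-ketone; the propargyl group comes from conjugate addition to a Δ8(14)-13-enone.
2. The enone comes from Birch reduction of a 13-methoxy aromatic ring C that is carried from the start (second dearomatisation).
3. The five-membered ring B with C7 outside the ring comes from an oxidative 1,2-aryl-shift contraction of a six-membered C6=C7 ring (a 1,2-dihydronaphthalene).
4. Ring A is closed by C3–C4 alkylation of a C19 acid dianion, then C4 methylation with the methyl entering anti to the axial C20 group.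
5. Key step: Meyers dearomatising tandem addition (vinyl = C4/C19) and alkylation (C1–C3) on a chiral 6-methoxy-1-naphthyloxazoline sets C5/C10 trans. Ring order: C (aromatic) → A → B (contraction) → C (reduced) → D.

Assumption and convention: 1 and 2 are catalogue compounds; intermediates are described with gibberellane numbering (C1–C20), β is the face of H-5, and the SMILES strings are authoritative for stereochemistry.

## Route

Step 1
Reactants: 1 6-methoxy-1-naphthoic acid; 2 (S)-tert-leucinol
Product: 4 (4S)-4-tert-butyl-2-(6-methoxynaphthalen-1-yl)-4,5-dihydro-1,3-oxazole, via hydroxy amide 3 (not isolated)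
Conditions: PPh3 (3 equiv), CCl4 (4 equiv), Et3N (3 equiv), MeCN/pyridine, 0 °C to rt
Reagents that add atoms: none
Why: Vorbrüggen–Krolikiewicz one-pot oxazoline synthesis (Appel-type activation, amide formation, then cyclodehydration of the β-hydroxy amide); the stereocentre of 2 is untouched.

Step 2
Reactants: 4 (4S)-4-tert-butyl-2-(6-methoxynaphthalen-1-yl)-4,5-dihydro-1,3-oxazole
Product: 6 (4S)-4-tert-butyl-2-[(1S,2S)-1-(3-chloropropyl)-6-methoxy-2-vinyl-1,2-dihydronaphthalen-1-yl]-4,5-dihydro-1,3-oxazole, via lithium aza-enolate 5 (not isolated)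
Conditions: CH2=CHLi (2.5 equiv, titrated stock solution), THF, −78 °C, 3 h; then ICH2CH2CH2Cl (4 equiv), −78 → 0 °C
Reagents that add atoms: vinyllithium ([Li]C=C); 1-chloro-3-iodopropane (ClCCCI)
Why: Meyers dearomatising tandem conjugate addition–alkylation: N-bound vinyllithium is delivered to C5 on the face anti to the tert-butyl group, and aza-enolate 5 is alkylated at C10 through the iodide terminus anti to the new vinyl group, which sets C5 (vinyl α) and quaternary C10 (chain β, oxazoline α) trans in one operation.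

Step 3
Reactants: 6 the vinyl/chloropropyl dihydronaphthalene oxazoline
Product: 8 C19 primary alcohol (C5 carries CH2CH2OH), via B-alkylborane 7 (not isolated)
Conditions: 9-borabicyclo[3.3.1]nonane (1.3 equiv), THF, 0 °C to rt; then 3 M NaOH, 30% H2O2, 0 °C
Reagents that add atoms: hydrogen peroxide (OO)
Why: Brown hydroboration–oxidation: the bulky borane adds anti-Markovnikov to the monosubstituted vinyl group much faster than to the cyclic styrene-type C6=C7 bond, and oxidation with retention gives the C19 alcohol without touching a stereocentre.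

Step 4
Reactants: 8 C19 primary alcohol
Product: 9 C19 carboxylic acid (C5 carries CH2CO2H)
Conditions: 2,2,6,6-tetramethylpiperidin-1-oxyl (7 mol%), NaOCl (2 mol%), NaClO2 (2 equiv), MeCN/phosphate buffer pH 6.7, 35 °C
Reagents that add atoms: sodium chlorite ([Na+].[O-]Cl=O)
Why: Anelli–Zhao oxoammonium/chlorite oxidation takes the primary alcohol to the acid at near-neutral pH, which spares the oxazoline, the alkyl chloride, the styrene and the anisole ring.

Step 5
Reactants: 9 C19 carboxylic acid
Product: 12 ring-A-closed benzyl ester (C4: β-CH3 and α-CO2Bn; C10: α-oxazoline; A/B trans), via cyclised acid 10 (not isolated), via methylated acid 11 (not isolated)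
Conditions: LiN(i-Pr)2 (2.3 equiv), THF/(Me2N)3PO, −78 → 45 °C; then LiN(i-Pr)2 (1.3 equiv), 0 → 40 °C, MeI (1.1 equiv), −20 °C; then BnBr (3 equiv), rt
Reagents that add atoms: iodomethane (CI); benzyl bromide (BrCc1ccccc1)
Why: Carboxylic acid dianion (enediolate) alkylations: 6-exo-tet displacement of chloride by C4 closes the trans-fused ring A, the regenerated dianion is methylated from the equatorial β-face because the axial C20 oxazoline blocks the α-face (C19 ends axial α, C18 β), and the carboxylate is then O-benzylated.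

Step 6
Reactants: 12 ring-A-closed benzyl ester
Product: 13 ring-contracted dimethyl acetal (five-membered ring B; C6 carries β-CH(OMe)2)
Conditions: TsOH·H2O (1.1 equiv), PhI(OH)OTs (1.2 equiv), MeOH, −10 °C to rt
Reagents that add atoms: methanol (CO)
Why: Oxidative ring contraction of a 1,2-dihydronaphthalene by a trivalent iodine reagent (semipinacol-type 1,2-aryl shift): the iodane adds to C6 on the β-face (pseudo-equatorial, because the α-axial approach is syn-diaxial to the protonated C20 oxazoline), methanol captures benzylic C7, and the ring bond C7–C8, which is antiperiplanar to the equatorial C6–I bond, migrates to C6 with loss of PhI, which leaves C7 as a β-CH(OMe)2 on C6.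

Step 7
Reactants: 13 ring-contracted dimethyl acetal
Product: 16 7,20-dialdehyde 19-benzyl ester, via oxazolinium triflate 14 (not isolated), via oxazolidine 15 (not isolated)
Conditions: MeOTf, CH2Cl2, rt; then NaBH4, THF/MeOH, 0 °C; then 2 M HCl, THF/H2O, rt
Reagents that add atoms: water (O)
Why: Meyers reductive oxazoline cleavage (N-methylation, hydride reduction to the oxazolidine, acid hydrolysis) unmasks the hindered quaternary C20 as an aldehyde while the same acid hydrolyses the C7 acetal; C6 can equilibrate to the more stable β-formyl epimer trans to C4.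

Step 8
Reactants: 16 7,20-dialdehyde 19-benzyl ester
Product: 17 7,20-diacid 19-benzyl ester
Conditions: NaClO2, NaH2PO4, 2-methyl-2-butene, t-BuOH/H2O, rt
Reagents that add atoms: sodium chlorite ([Na+].[O-]Cl=O)
Why: Pinnick (Lindgren–Kraus) oxidation converts both aldehydes to carboxylic acids without epimerising C6, the hypochlorite by-product being scavenged by the alkene before it can chlorinate the anisole ring.

Step 9
Reactants: 17 7,20-diacid 19-benzyl ester
Product: 20 13-oxo-Δ8(14)-enone 7,19,20-triacid (H-9 β), via dihydroanisole triacid 18 (not isolated), via deconjugated enone 19 (not isolated)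
Conditions: Li (14 equiv), NH3(l)/THF, t-BuOH, −78 → −33 °C; NH4Cl; then 2 M HCl, THF/H2O, rt → 45 °C
Reagents that add atoms: water (O)
Why: Birch reduction cleaves the benzyl ester to the carboxylate and reduces the anisole ring to the 1-methoxy-1,4-diene (H added at C14 and C11); enol ether hydrolysis and acid-catalysed conjugation then give the Δ8(14)-13-enone, with the γ-carbon C9 protonated under equilibrium (dienol) control to the 9β-H epimer (C11 pseudo-equatorial on ring B).

Step 10
Reactants: 20 13-oxo-Δ8(14)-enone triacid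
Product: 23 8β-propargyl 13-ketone triacid, via tris(trimethylsilyl) ester 21 (not isolated), via silylated adduct 22 (not isolated)
Conditions: (Me3Si)2NH, Me3SiCl (cat.), CH2Cl2, 40 °C, evaporate; then CH2=C=CHSnBu3 (2 equiv), TiCl4 (3 equiv), CH2Cl2, −78 °C; 1 M HCl work-up
Reagents that add atoms: tributyl(propa-1,2-dien-1-yl)stannane (C=C=C[Sn](CCCC)(CCCC)CCCC)
Why: Hosomi–Sakurai-type conjugate propargylation (SE2′ attack of the allenylstannane on the TiCl4-activated enone, carboxyls transiently masked as silyl esters): axial attack on C8 from the β-face, anti to the axial C20 carboxyl, gives the cis-fused B/C hydrindanone with the propargyl group syn to H-9.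

Step 11
Reactants: 23 8β-propargyl 13-ketone triacid
Product: 24 the target gibberellin, ent-13-hydroxygibberell-16-ene-7,19,20-trioic acid
Conditions: SmI2 (6 equiv), (Me2N)3PO, t-BuOH, THF, 0 °C to rt; 1 M HCl work-up
Reagents that add atoms: none
Why: SmI2-mediated ketyl–alkyne reductive cyclisation (Stork-type 5-exo-dig): the C13 ketyl adds to the internal alkyne carbon C16 and the vinyl radical is reduced and protonated, which forms ring D with the 13-OH and the exocyclic methylene; the bridge geometry allows only one configuration at C13.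

## Compound list

1 | 6-methoxy-1-naphthoic acid | OC(=O)c1cccc2cc(OC)ccc12 | starting material
2 | (S)-tert-leucinol, (2S)-2-amino-3,3-dimethylbutan-1-ol | N[C@@H](C(C)(C)C)CO | starting material
3 | N-[(2S)-1-hydroxy-3,3-dimethylbutan-2-yl]-6-methoxynaphthalene-1-carboxamide | COc1ccc2c(C(=O)N[C@@H](C(C)(C)C)CO)cccc2c1 | intermediate
4 | (4S)-4-tert-butyl-2-(6-methoxynaphthalen-1-yl)-4,5-dihydro-1,3-oxazole | COc1ccc2c(C3=N[C@@H](C(C)(C)C)CO3)cccc2c1 | intermediate
5 | lithium aza-enolate: 6-methoxy-2-vinyl-1,2-dihydronaphthalene with exocyclic C10=C20 N-lithio ketene N,O-acetal | COc1ccc2c(c1)C=C[C@H](C=C)C2=C1N([Li])[C@@H](C(C)(C)C)CO1 | intermediate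
6 | (4S)-4-tert-butyl-2-[(1S,2S)-1-(3-chloropropyl)-6-methoxy-2-vinyl-1,2-dihydronaphthalen-1-yl]-4,5-dihydro-1,3-oxazole (vinyl α on C5, chloropropyl β on C10) | COc1ccc2c(c1)C=C[C@H](C=C)[C@]2(CCCCl)C1=N[C@@H](C(C)(C)C)CO1 | intermediate
7 | B-alkyl-9-borabicyclo[3.3.1]nonane adduct of 6 (boron on C19) | COc1ccc2c(c1)C=C[C@H](CCB3C4CCCC3CCC4)[C@]2(CCCCl)C1=N[C@@H](C(C)(C)C)CO1 | intermediate
8 | C19 primary alcohol: as 6 with CH2CH2OH on C5 | COc1ccc2c(c1)C=C[C@H](CCO)[C@]2(CCCCl)C1=N[C@@H](C(C)(C)C)CO1 | intermediate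
9 | C19 carboxylic acid: as 6 with CH2CO2H on C5 | COc1ccc2c(c1)C=C[C@H](CC(=O)O)[C@]2(CCCCl)C1=N[C@@H](C(C)(C)C)CO1 | intermediate
10 | cyclised acid: ring A closed trans-fused, C4-H carboxylic acid (C4 epimers) | COc1ccc2c(c1)C=C[C@@H]3C(C(=O)O)CCC[C@@]23C4=N[C@@H](C(C)(C)C)CO4 | intermediate
11 | methylated acid: C4 with β-CH3 and α-CO2H | COc1ccc2c(c1)C=C[C@@H]3[C@](C)(C(=O)O)CCC[C@@]23C4=N[C@@H](C(C)(C)C)CO4 | intermediate
12 | benzyl ester of 11: tricyclic C6=C7 dihydronaphthalene, C4 β-CH3/α-CO2Bn, C10 α-oxazoline, 13-methoxy arene | COc1ccc2c(c1)C=C[C@@H]3[C@](C)(C(=O)OCc5ccccc5)CCC[C@@]23C4=N[C@@H](C(C)(C)C)CO4 | intermediate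
13 | ring-contracted acetal: five-membered ring B, C6 β-CH(OMe)2, otherwise as 12 | COc1ccc2c(c1)[C@@H](C(OC)OC)[C@@H]3[C@](C)(C(=O)OCc5ccccc5)CCC[C@@]23C4=N[C@@H](C(C)(C)C)CO4 | intermediate
14 | N-methyloxazolinium triflate of 13 | COc1ccc2c(c1)[C@@H](C(OC)OC)[C@@H]3[C@](C)(C(=O)OCc5ccccc5)CCC[C@@]23C4=[N+](C)[C@@H](C(C)(C)C)CO4.[O-]S(=O)(=O)C(F)(F)F | intermediate
15 | N-methyloxazolidine from 14 (C20 epimers) | COc1ccc2c(c1)[C@@H](C(OC)OC)[C@@H]3[C@](C)(C(=O)OCc5ccccc5)CCC[C@@]23C4N(C)[C@@H](C(C)(C)C)CO4 | intermediate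
16 | 7,20-dialdehyde 19-benzyl ester (C6 β-CHO, C10 α-CHO) | COc1ccc2c(c1)[C@@H](C=O)[C@@H]3[C@](C)(C(=O)OCc4ccccc4)CCC[C@@]23C=O | intermediate
17 | 7,20-diacid 19-benzyl ester, 13-methoxy aromatic ring C | COc1ccc2c(c1)[C@@H](C(=O)O)[C@@H]3[C@](C)(C(=O)OCc4ccccc4)CCC[C@@]23C(=O)O | intermediate
18 | dihydroanisole triacid: 13-methoxy-12-ene, 8(9)-ene | COC1=CCC2=C(C1)[C@@H](C(=O)O)[C@@H]3[C@](C)(C(=O)O)CCC[C@@]23C(=O)O | intermediate
19 | deconjugated enone triacid: 13-oxo-8(9)-ene | O=C1CCC2=C(C1)[C@@H](C(=O)O)[C@@H]3[C@](C)(C(=O)O)CCC[C@@]23C(=O)O | intermediate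
20 | conjugated enone triacid: 13-oxo-8(14)-ene, H-9 β | O=C1CC[C@@H]2C(=C1)[C@@H](C(=O)O)[C@@H]3[C@](C)(C(=O)O)CCC[C@@]23C(=O)O | intermediate
21 | tris(trimethylsilyl) ester of 20 | O=C1CC[C@@H]2C(=C1)[C@@H](C(=O)O[Si](C)(C)C)[C@@H]3[C@](C)(C(=O)O[Si](C)(C)C)CCC[C@@]23C(=O)O[Si](C)(C)C | intermediate
22 | tris(trimethylsilyl) ester of 23 | O=C1CC[C@@H]2[C@](CC#C)(C1)[C@@H](C(=O)O[Si](C)(C)C)[C@@H]3[C@](C)(C(=O)O[Si](C)(C)C)CCC[C@@]23C(=O)O[Si](C)(C)C | intermediate
23 | 8β-propargyl 13-ketone 7,19,20-triacid (B/C cis, H-9 β) | O=C1CC[C@@H]2[C@](CC#C)(C1)[C@@H](C(=O)O)[C@@H]3[C@](C)(C(=O)O)CCC[C@@]23C(=O)O | intermediate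
24 | the target gibberellin, ent-13-hydroxygibberell-16-ene-7,19,20-trioic acid | C=C1C[C@]23C[C@@]1(O)CC[C@H]2[C@]1(C(=O)O)CCC[C@@](C)(C(=O)O)[C@H]1[C@@H]3C(=O)O | target

## Step count and risks

Total step count: 11. Longest linear sequence: 11 steps from 1 (fully linear).

Steps most likely to fail:

Step 6. The trivalent iodine ring contraction has no precedent on a trans-fused substrate with a quaternary C10, and trans-dimethoxylation or neighbouring-group capture may compete. The fallback sets out from 12 and comes back at 13. N-bromosuccinimide in wet THF (1 equiv TsOH·H2O) forms the bromonium ion on the open β-face and water opens it at benzylic C7, which gives the diequatorial trans-bromohydrin F1 (6β-Br, 7α-OH). Its magnesium alkoxide (1 equiv i-PrMgCl, toluene, 80 °C) undergoes a Tiffeneau-type semipinacol contraction, the ring bond C7–C8 shifting anti to the equatorial bromide, to give the ring-contracted 6β-formyl oxazoline F2. Acetalisation (HC(OMe)3, MeOH, cat. TsOH·H2O) returns 13.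

Step 10. A quaternary centre is formed next to the C6 carboxyl on a transiently silylated triacid, and the tin reagent and the face selectivity are both untested here. The fallback sets out from 20 and comes back at 24. Me3SiCHN2 in MeOH/toluene gives the trimethyl ester F3. Sakurai conjugate addition of (2-bromoallyl)trimethylsilane with TiCl4 (CH2Cl2, −78 °C) gives the 8β-(2-bromoallyl) ketone triester F4. An intramolecular Nozaki–Hiyama–Kishi reaction (CrCl2, cat. NiCl2, DMF) closes ring D to the trimethyl ester of the target F5. n-PrSLi in (Me2N)3PO then cleaves the three methyl esters by SN2 attack to give 24.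

Step 11. Three free carboxylic acids may protonate the ketyl early and favour simple ketone reduction over cyclisation. The fallback sets out from 23 and comes back at 24. Markovnikov hydroiodination of the alkyne (Me3SiCl, NaI, H2O, MeCN) gives the 2-iodoallyl ketone triacid F6. Ring D is then closed by intramolecular Nozaki–Hiyama–Kishi addition of the vinylchromium to the C13 ketone (excess CrCl2, cat. NiCl2, DMF).

Further compounds

F1 | step 6 | trans-bromohydrin of 12 (6β-Br, 7α-OH) | COc1ccc2c(c1)[C@H](O)[C@@H](Br)[C@@H]3[C@](C)(C(=O)OCc5ccccc5)CCC[C@@]23C4=N[C@@H](C(C)(C)C)CO4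
F2 | step 6 | ring-contracted 6β-formyl oxazoline benzyl ester | COc1ccc2c(c1)[C@@H](C=O)[C@@H]3[C@](C)(C(=O)OCc5ccccc5)CCC[C@@]23C4=N[C@@H](C(C)(C)C)CO4
F3 | step 10 | trimethyl ester of 20 | O=C1CC[C@@H]2C(=C1)[C@@H](C(=O)OC)[C@@H]3[C@](C)(C(=O)OC)CCC[C@@]23C(=O)OC
F4 | step 10 | 8β-(2-bromoallyl) 13-ketone trimethyl ester | O=C1CC[C@@H]2[C@](CC(Br)=C)(C1)[C@@H](C(=O)OC)[C@@H]3[C@](C)(C(=O)OC)CCC[C@@]23C(=O)OC
F5 | step 10 | trimethyl ester of the target, trimethyl ent-13-hydroxygibberell-16-ene-7,19,20-trioate | C=C1C[C@]23C[C@@]1(O)CC[C@H]2[C@]1(C(=O)OC)CCC[C@@](C)(C(=O)OC)[C@H]1[C@@H]3C(=O)OC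
F6 | step 11 | 8β-(2-iodoallyl) 13-ketone triacid | O=C1CC[C@@H]2[C@](CC(I)=C)(C1)[C@@H](C(=O)O)[C@@H]3[C@](C)(C(=O)O)CCC[C@@]23C(=O)O
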